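The constants were set for the occasion.

Which way does the substrate go in this flask, to product or to homo dimer, and can I see that without integrating the whole flask?

substrate 19 mM; gas phase 10 mM (held); catalyst 2.7 mol%; added ligand 1.4 mM; time 10 d

    catalyst + added ligand ⇌ idle complex, settled at all times (K1 = 1800 M⁻¹)
    gas phase ⇌ dissolved gas, rate k2*(csat - [dissolved gas]) (k2 = 5.5 × 10⁻⁵ s⁻¹, csat = 10 mM)
    2 substrate → homo dimer (k3 = 8.1 × 10⁻⁴ M⁻¹ s⁻¹)
    substrate + dissolved gas + catalyst → catalyst + product (k4 = 54 M⁻² s⁻¹)

- the product standing at 10 d, as a percentage of the substrate charged
- concentration of dissolved gas in solution at 2.5 d, in percent of saturation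
- the change that raises the amount of product at 10 d, in percent of the substrate charged most ("none" if none brings more than 2 percentage points) (violet / grey / teal / none)
- amount of product at 10 d, in percent of the substrate charged, after teal

- violet: doubling the saturation concentration of gas phase, all else as stated
- grey: doubling the amount of catalyst, all else as stated
- teal: doubling the transfer coefficient of step 2, all else as stated

1. I looked for two rates. Gas enters an empty solution at 1.98 mM h⁻¹, and each product takes up one gas. The dimer step at the charge uses substrate at 2.11 mM h⁻¹, slightly faster. I took gas capture as quick: the half-life of dissolved gas by the product step alone, at the charged concentrations, is 0.37 h, short against 10 d.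

2. The dimer rate falls with the square of c_substrate, while I held the feed at its empty-solution value. Setting them equal gives the crossing concentration c*, the c_substrate at which control changes hands: 18.4 mM. This flask starts just above it.

3. Integrating with that constant feed gives an estimated ceiling on the yield. With x as the charge over c*, it is close to 3/(1 + 2√(1 + x·x)). That gives 77.5 % here, and I expected less, since dissolved gas does not stay at zero. Teal, doubling the transfer coefficient, and violet, doubling the saturation concentration, each raise c* equally, to an estimated ceiling of 86.3 %. Grey doubles the catalyst, which does not enter c*, so I could not rank grey this way.

4. The feed delivers one charge in 0.400 d. That leaves about 9.98 uptake time constants before 2.5 d, so I put sat near 100 %.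

5. The forecast gave y 64 % (61 % to 67 %), sat 99.9 %, best violet and yb 71 %, on this ground: “Gas transfer limits the rate and dissolved gas starts at zero, so dimerisation wins early”.

6. The simulation gave y 63.7 %, sat >99.9 %, best violet (gain 9.6 percentage points, against 7.3 points for teal and 6.3 points for grey) and yb 71.1 %. The forecast stands on all four.

7. My ceiling stood 14 points above the flask's yield. Without the dimer step the yield is 100 % against 63.7 %, so that step is the main reason why this flask falls short of the full charge.

8. In the neighbour flask with 76 mM of substrate, c* stays 18.4 mM, the charge is 4.13 times c*, and the same reckoning gives 31.6 %. The simulation gives 31.0 %.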